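Ring A (C1 benzoyl, C2 OH, C3 prenyl, C4 OMe, C5 prenyl, C6 OMe) carries oxygen on C2, C4 and C6 and carbon on C1, C3 and C5, and C1 sits between the benzoyl carbonyl and the C2 and C6 oxygens: the pattern of a folded benzoyl tetraketide. The route therefore disconnects the C1–C2 bond. The precursor is a fully substituted 2-pyrone, 4-methoxy-6-phenacyl-3,5-diprenyl-2H-pyran-2-one, which masks the open chain. Mg(OMe)2 opens its lactone and the phenacyl carbon closes onto the released ester in a Claisen condensation, so one operation creates ring A with both prenyl groups and the C4 methyl ether already in place. A single selective O-methylation finishes the synthesis.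

Key step: step 8

Remark: the target has no stereocentre; enol ether 7 is drawn as its Z isomer but would be used as the E/Z mixture, and the sp3 centres of the transient intermediates 8 and 13 are left undefined because they become sp2 carbons.

Step 1
Reactants: 1 dimethyl malonate; 2 prenyl bromide (1-bromo-3-methylbut-2-ene)
Product: 3 dimethyl 2-(3-methylbut-2-en-1-yl)malonate
Conditions: NaH (1.0 equiv), 1 (1.5 equiv), THF, 0 °C; then 2, 0 °C to rt; distillation
Reagents that add atoms: none
Why: Malonic ester alkylation, an SN2 displacement at the primary allylic carbon by the sodium malonate, with the excess of 1 suppressing double alkylation.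

Step 2
Reactants: 3 dimethyl 2-(3-methylbut-2-en-1-yl)malonate
Product: 4 2-(3-methylbut-2-en-1-yl)malonic acid
Conditions: KOH (3 equiv), MeOH/H2O, rt; then cold 1 M HCl to pH 2, EtOAc extraction, no heating
Reagents that add atoms: KOH (potassium hydroxide), [K+].[OH-]
Why: Ester saponification of both methyl esters followed by cold acidification should give the diacid without decarboxylation, which needs heat, and without touching the trisubstituted alkene.

Step 3
Reactants: 4 2-(3-methylbut-2-en-1-yl)malonic acid
Product: 5 2-(3-methylbut-2-en-1-yl)malonyl dichloride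
Conditions: (COCl)2 (2.5 equiv), DMF (cat.), CH2Cl2, 0 °C to rt; volatiles removed, used crude at once
Reagents that add atoms: oxalyl chloride, O=C(Cl)C(=O)Cl
Why: Acid chloride formation through the chloroiminium (Vilsmeier-type) catalyst runs at or below room temperature and the HCl leaves as gas, conditions under which acid chlorides bearing prenyl groups are routinely prepared.

Step 4
Reactants: 6 6-methylhept-5-en-2-one
Product: 7 (Z)-trimethyl[(6-methylhepta-2,5-dien-2-yl)oxy]silane
Conditions: Me3SiCl (1.3 equiv), NaI (1.3 equiv), Et3N (1.6 equiv), MeCN, rt; pentane extraction, distillation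
Reagents that add atoms: chlorotrimethylsilane, C[Si](C)(C)Cl
Why: Thermodynamic silyl enol ether formation: iodotrimethylsilane formed in the flask silylates the ketone reversibly in the presence of Et3N, which should favour the more substituted C2=C3 enol ether over the terminal one, and both geometric isomers serve equally in step 5.

Step 5
Reactants: 7 (Z)-trimethyl[(6-methylhepta-2,5-dien-2-yl)oxy]silane; 5 2-(3-methylbut-2-en-1-yl)malonyl dichloride
Product: 9 4-hydroxy-6-methyl-3,5-bis(3-methylbut-2-en-1-yl)-2H-pyran-2-one, via diketo acid chloride 8 (not isolated)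
Conditions: 5 (1.0 equiv), 7 (1.1 equiv), Et2O, −78 °C to 0 °C; extraction into cold aq NaHCO3, acidification to pH 3, extraction
Reagents that add atoms: none
Why: Effenberger-type pyrone synthesis: the nucleophilic C3 of the silyl enol ether is acylated by one acyl chloride group with loss of Me3SiCl to give 8, whose methyl ketone enol oxygen then closes onto the second acyl chloride (lactonisation), and enolisation of the ring ketone gives the 4-hydroxy-2-pyrone.

Step 6
Reactants: 9 4-hydroxy-6-methyl-3,5-bis(3-methylbut-2-en-1-yl)-2H-pyran-2-one
Product: 10 4-methoxy-6-methyl-3,5-bis(3-methylbut-2-en-1-yl)-2H-pyran-2-one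
Conditions: Me2SO4 (1.2 equiv), K2CO3 (2 equiv), acetone, reflux
Reagents that add atoms: dimethyl sulfate, COS(=O)(=O)OC
Why: Williamson-type O-methylation of the potassium salt of the vinylogous acid with a hard electrophile should occur on the C4 oxygen and give the 4-methoxy-2-pyrone, as is usual for 4-hydroxy-2-pyrones under carbonate and dialkyl sulfate conditions.

Step 7
Reactants: 10 4-methoxy-6-methyl-3,5-bis(3-methylbut-2-en-1-yl)-2H-pyran-2-one; 11 methyl benzoate
Product: 12 4-methoxy-3,5-bis(3-methylbut-2-en-1-yl)-6-(2-oxo-2-phenylethyl)-2H-pyran-2-one
Conditions: LiN(i-Pr)2 (2.2 equiv), THF, −78 °C; then 11 (1.1 equiv), −78 to −30 °C; aq NH4Cl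
Reagents that add atoms: none
Why: With C3 and C5 substituted, the amide base can only deprotonate the C6 methyl group to a doubly vinylogous ester enolate, which undergoes a crossed Claisen acylation with the non-enolisable ester, and the second equivalent of base converts the more acidic product into its enolate so that the new ketone is not attacked again.

Step 8
Reactants: 12 4-methoxy-3,5-bis(3-methylbut-2-en-1-yl)-6-(2-oxo-2-phenylethyl)-2H-pyran-2-one
Product: 14 (2,6-dihydroxy-4-methoxy-3,5-bis(3-methylbut-2-en-1-yl)phenyl)(phenyl)methanone, via ring-opened diketo ester 13 (not isolated)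
Conditions: Mg(OMe)2 (8 equiv), MeOH, reflux, N2; then cold 1 M HCl, EtOAc
Reagents that add atoms: none
Why: Mg(OMe)2 first forms the magnesium enolate of the phenacyl group, and methoxide then adds to the lactone carbonyl (pyrone C2) and cleaves the C2–O1 bond, giving methyl ester 13 as a magnesium 1,3-diketonate in which the enol ether double bond inherited from the pyrone (pyrone C3=C4) keeps the ester and the diketonate on the same side. The central diketonate carbon (the former phenacyl CH2, future C1) attacks the ester carbonyl (future C2), methoxide is expelled and the resulting cyclohexenetrione enolises to the phenol, so ring A is closed through one new C1–C2 bond in a 6-exo-trig Claisen (Dieckmann-type) mode. The closest known reaction type is the Mg(OMe)2-mediated recyclisation of 6-(2-oxoalkyl)-4-oxy-2-pyrones to acylphloroglucinols, the laboratory form of polyketide Claisen folding. No stereocentre is formed, and the single sp3 centre of 13 (the prenyl-bearing CH) becomes aromatic C5. The step needs Claisen closure to win over aldol closure and carbon attack to win over oxygen attack: the carbon alpha to the ester carries a prenyl group and no hydrogen, so an aldol adduct at the benzoyl carbonyl cannot aromatise and reverts, while reclosure through the enolate oxygen only returns 12. Magnesium chelation keeps the diketonate a carbon nucleophile and shields the benzoyl group from retro-Claisen cleavage, and the irreversible aromatisation should drain all equilibria towards 14.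

Step 9
Reactants: 14 (2,6-dihydroxy-4-methoxy-3,5-bis(3-methylbut-2-en-1-yl)phenyl)(phenyl)methanone
Product: 15 (2-hydroxy-4,6-dimethoxy-3,5-bis(3-methylbut-2-en-1-yl)phenyl)(phenyl)methanone
Conditions: Me2SO4 (1.1 equiv), K2CO3 (1.5 equiv), acetone, rt to 40 °C
Reagents that add atoms: dimethyl sulfate, COS(=O)(=O)OC
Why: Williamson O-methylation of either of the two equivalent ortho hydroxyls can give only 15, and the remaining hydroxyl is then held in a six-membered hydrogen bond to the benzoyl oxygen, which should stop the reaction at the monoether with about one equivalent of dimethyl sulfate.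

Compound list
1 | dimethyl malonate | COC(=O)CC(=O)OC | starting material
2 | prenyl bromide (1-bromo-3-methylbut-2-ene) | CC(C)=CCBr | starting material
3 | dimethyl 2-(3-methylbut-2-en-1-yl)malonate | COC(=O)C(CC=C(C)C)C(=O)OC | intermediate
4 | 2-(3-methylbut-2-en-1-yl)malonic acid | OC(=O)C(CC=C(C)C)C(=O)O | intermediate
5 | 2-(3-methylbut-2-en-1-yl)malonyl dichloride | O=C(Cl)C(CC=C(C)C)C(=O)Cl | intermediate
6 | 6-methylhept-5-en-2-one | CC(=O)CCC=C(C)C | starting material
7 | (Z)-trimethyl[(6-methylhepta-2,5-dien-2-yl)oxy]silane (E/Z mixture usable) | C/C(O[Si](C)(C)C)=C/CC=C(C)C | intermediate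
8 | 2,4-bis(3-methylbut-2-en-1-yl)-3,5-dioxohexanoyl chloride (diastereomer mixture, not isolated) | CC(=O)C(CC=C(C)C)C(=O)C(CC=C(C)C)C(=O)Cl | intermediate
9 | 4-hydroxy-6-methyl-3,5-bis(3-methylbut-2-en-1-yl)-2H-pyran-2-one | CC1=C(CC=C(C)C)C(O)=C(CC=C(C)C)C(=O)O1 | intermediate
10 | 4-methoxy-6-methyl-3,5-bis(3-methylbut-2-en-1-yl)-2H-pyran-2-one | COC1=C(CC=C(C)C)C(=O)OC(C)=C1CC=C(C)C | intermediate
11 | methyl benzoate | COC(=O)c1ccccc1 | starting material
12 | 4-methoxy-3,5-bis(3-methylbut-2-en-1-yl)-6-(2-oxo-2-phenylethyl)-2H-pyran-2-one | COC1=C(CC=C(C)C)C(=O)OC(CC(=O)c2ccccc2)=C1CC=C(C)C | intermediate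
13 | methyl (2E)-3-methoxy-2,4-bis(3-methylbut-2-en-1-yl)-5,7-dioxo-7-phenylhept-2-enoate (racemic at C4, not isolated) | COC(=O)/C(CC=C(C)C)=C(/OC)C(CC=C(C)C)C(=O)CC(=O)c1ccccc1 | intermediate
14 | (2,6-dihydroxy-4-methoxy-3,5-bis(3-methylbut-2-en-1-yl)phenyl)(phenyl)methanone | COc1c(CC=C(C)C)c(O)c(C(=O)c2ccccc2)c(O)c1CC=C(C)C | intermediate
15 | (2-hydroxy-4,6-dimethoxy-3,5-bis(3-methylbut-2-en-1-yl)phenyl)(phenyl)methanone | COc1c(CC=C(C)C)c(O)c(C(=O)c2ccccc2)c(OC)c1CC=C(C)C | target

Total step count: 9 steps.
Longest linear sequence: 8 steps (steps 1, 2, 3, 5, 6, 7, 8, 9, from dimethyl malonate); step 4 is a one-step branch that joins at step 5.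

Steps most likely to fail

Step 8 (key step). The hindered, electron-rich lactone of the enolised substrate may open slowly. The opened ester may simply reclose to the pyrone. The benzoyl group may be lost by retro-Claisen cleavage, or the diketone may close through oxygen onto the methoxy-bearing alkene carbon. The fallback builds ring A from a preformed arene and sets out from 2. Commercial 2,4,6-trihydroxybenzophenone would be C-prenylated at both free ring positions with 2 (2.2 equiv) in aqueous KOH at 0 °C. This is a known type of phloroglucinol alkylation that is expected to need chromatographic separation from mono- and over-alkylated material. It should give 2,4,6-trihydroxy-3,5-bis(3-methylbut-2-en-1-yl)benzophenone F1. Treatment of this with Me2SO4 (2.1 equiv) and K2CO3 in acetone should methylate the free C4 hydroxyl and one of the two chelated hydroxyls, so the fallback comes back to the route at 15.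

Step 5. The HCl liberated on ring closure may add to the prenyl double bonds or desilylate 7 before it has reacted. Acylation may occur on oxygen in place of carbon. The minor terminal enol ether regioisomer may carry through. The dichloride may self-condense through its ketene. The fallback avoids acid chlorides altogether and sets out from 6. Carboxylation at the methyl group with dimethyl carbonate and NaH in THF should give methyl 7-methyl-3-oxooct-6-enoate F2. C-alkylation with 2 and K2CO3 in acetone should give methyl 7-methyl-2-(3-methylbut-2-en-1-yl)-3-oxooct-6-enoate F3. Its dianion (NaH, then n-BuLi, THF, 0 °C) would be acetylated at the gamma carbon with N-methoxy-N-methylacetamide to give methyl 2,4-bis(3-methylbut-2-en-1-yl)-3,5-dioxohexanoate F4. Lactonisation with DBU in toluene at reflux then comes back to the route at 9.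

Step 7. Proton transfer from the more acidic product to unreacted lateral anion may stall conversion. The amide base may add to the ester or the lactone carbonyl. A second acylation may occur. The fallback lowers the oxidation level of the electrophile and sets out from 10. Deprotonation with LiN(i-Pr)2 (1.1 equiv) in THF at −78 °C and addition of benzaldehyde (a fast aldol addition that needs one equivalent of base) should give racemic 6-(2-hydroxy-2-phenylethyl)-4-methoxy-3,5-bis(3-methylbut-2-en-1-yl)-2H-pyran-2-one F5. Oxidation of the benzylic alcohol with Dess–Martin periodinane and NaHCO3 in CH2Cl2 then comes back to the route at 12.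

Further compounds
F1 | step 8 | 2,4,6-trihydroxy-3,5-bis(3-methylbut-2-en-1-yl)benzophenone | O=C(c1ccccc1)c1c(O)c(CC=C(C)C)c(O)c(CC=C(C)C)c1O
F2 | step 5 | methyl 7-methyl-3-oxooct-6-enoate | COC(=O)CC(=O)CCC=C(C)C
F3 | step 5 | methyl 7-methyl-2-(3-methylbut-2-en-1-yl)-3-oxooct-6-enoate (racemic) | COC(=O)C(CC=C(C)C)C(=O)CCC=C(C)C
F4 | step 5 | methyl 2,4-bis(3-methylbut-2-en-1-yl)-3,5-dioxohexanoate (diastereomer mixture) | COC(=O)C(CC=C(C)C)C(=O)C(CC=C(C)C)C(C)=O
F5 | step 7 | 6-(2-hydroxy-2-phenylethyl)-4-methoxy-3,5-bis(3-methylbut-2-en-1-yl)-2H-pyran-2-one (racemic) | COC1=C(CC=C(C)C)C(=O)OC(CC(O)c2ccccc2)=C1CC=C(C)C
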